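The rate constants were chosen freely; the rest is arithmetic.

We read this flask at 30 min, and the decision for the next run is whether to stop there or leave it longer.

substrate 37 mM; reagent in the second phase 40.7 mM; time 30 min; volume of the second phase over the first 0.25

    target ⇌ isomer of the product (K1 = 1.6, k1 = 0.19 /min)
    reagent in the reaction phase + target → over-reacted product (k2 = 1.9 /M/min)
    reagent in the reaction phase ⇌ reagent in the second phase, rate k3*([reagent in the reaction phase] - [reagent in the second phase]/K3) per volume of the first phase (K3 = 0.75, k3 = 0.014 /min)
    substrate + target → side product (k4 = 2.4 /M/min)
    substrate + reagent in the reaction phase → target (k5 = 2.1 /M/min)

- percentages count the substrate that a species holds: one side product counts as two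
- in the second phase: reagent in the second phase; everything else is in the first
- charges count per volume of the first phase; a concentration in a rate is the amount of a species over the volume of its own phase; every rate counts per litre of the first phase
- run time (flask): 30 min

- the target standing at 30 min, as a percentage of the substrate charged
- part of the substrate charged that has reacted at 30 min

Target swaps with its isomer with a relaxation half-life of 2.25 min, short against the time of reading, so we treat the two as one pair, which the steps to side product and over-reacted product drain. Counting forward flow alone, the second phase empties at 0.0747 /min, a half-life of 9.28 min. By the reading it has delivered 36.4 mM of reagent, nearly all of the substrate charged, and its feed has fallen from 3.04 mM/min to 0.324 mM/min. If each delivered reagent either still stands or has turned one substrate, then c(substrate) and c(reagent in the reaction phase) are about equal. Setting the feed equal to the use in making target gives both as 12.4 mM, so we reckon 66.5% of the substrate reacted.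

The pair stops growing when target stands at its rate of making divided by the two losses per unit of target. With substrate short this tends to 1.11 times c(substrate), and with reagent short to 0.875 times c(reagent in the reaction phase). Joining the two ends at our equal concentrations gives the balance level, the target at which making and loss match at that moment, 6.06 mM, or 16.4% of the charge. The pair moves towards it with a time of 48.7 min, longer than the reading time, so we expect target to lag below that level at the reading. We plan to stop at the reading, since in our reckoning the balance level falls as the feed falls.

The forecast gives 12.7% for target and 66.5% reacted, with target “held down by isomerisation and by the side and over-reaction steps”. That value lies under our balance level, the side on which we expected target to stand.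

The flask gives 12.3% of target and 63.8% reacted. The neighbouring flask, left until 80 min, holds substrate at 7.88% and reagent in the reaction phase at 6.97 mM. From these readings its balance level is 5.70% of the charge, lower than the 16.4% we reckoned for the first flask. Target in that neighbouring flask stands above this level, at 10.8%, while side product there has reached 45.9%.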